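**Retrosynthetic overview**
- The last bond made is C8'–C9' of the (E,E)-diene, by Pd alkenyl–alkenyl coupling of a hydrozirconated alkynyl dioxolane with (1E,4Z)-1-iodohepta-1,4-diene. The oxidisable triene therefore never meets O2 or radical chemistry.
- The only ring, the 1,2-dioxolane, closes as in the presumed biogenesis: a C5 tertiary hydroperoxide adds 5-exo-trig to the (E)-β-methyl enoate.
- This closure is run on the racemic hydroperoxide under a chiral bifunctional superbase. The catalyst sets C3, and C5 is sorted because the two products are separable diastereomers.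
- The hydroperoxide comes from a 1,1-disubstituted alkene, O2 and Co–H (hydrogen-atom transfer), in the presence of the enoate and a terminal alkyne.
- The skipped dienyne ester comes from deca-1,9-diyne (α-hydroalumination of one terminus) and methyl (E)-4-bromo-3-methylbut-2-enoate.

Assumption: the sense of induction of the catalyst in step 4 cannot be predicted for this new substrate class. Whichever enantiomer gives 3R is used, both being equally accessible.

**Step 1**
Reactants: 1 methyl 3-methylbut-2-enoate
Product: 2 methyl (2E)-4-bromo-3-methylbut-2-enoate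
Conditions: NBS (1.0 equiv), AIBN (2 mol %), PhCF3, reflux, 2 h; E separated from Z on SiO2
Reagents that add atoms: N-bromosuccinimide, O=C1CCC(=O)N1Br
Why: In this Wohl–Ziegler allylic bromination the delocalised allyl radical is brominated at either γ-methyl, giving separable E and Z bromides (about 1:1), and only the E isomer (CH2Br trans to CO2Me) is kept, which fixes the enoate geometry read by the catalyst in step 4; no stereocentre is formed.

**Step 2**
Reactants: 3 deca-1,9-diyne; 2 methyl (2E)-4-bromo-3-methylbut-2-enoate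
Product: 5 methyl (2E)-3-methyl-5-methylidenetridec-2-en-12-ynoate, via alkenylalane 4 (not isolated)
Conditions: 3 (3 equiv), Ni(dppp)Cl2 (3 mol %), DIBAL-H (1.0 equiv), THF, 0 to 22 °C, 2 h; then 2 (0.8 equiv), Pd(PPh3)4 (5 mol %), 0 to 22 °C; aq. Rochelle salt; excess 3 recovered
Reagents that add atoms: diisobutylaluminium hydride, CC(C)C[AlH]CC(C)C (the Al(iBu)2 group is present only in 4; only its H stays in 5)
Why: Ni(dppp)-catalysed α-selective (Markovnikov) hydroalumination of one alkyne terminus gives the internal alkenylalane, and a Negishi-type Pd-catalysed alkenylalane–allyl halide coupling joins it to the unhindered CH2 end of the π-allyl with retention of the E-enoate; the excess of nonpolar diyne suppresses double reaction, and all Al–H is consumed before ester 2 is added.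

**Step 3**
Reactants: 5 methyl (2E)-3-methyl-5-methylidenetridec-2-en-12-ynoate
Product: 7 methyl (2E)-5-hydroperoxy-3,5-dimethyltridec-2-en-12-ynoate (racemic at C5), via triethylsilyl peroxide 6 (not isolated)
Conditions: Co(thd)2 (10 mol %), Et3SiH (2 equiv), O2 (1 atm), ClCH2CH2Cl, 22 °C; then cat. HCl, MeOH, 0 °C
Reagents that add atoms: dioxygen, O=O; triethylsilane, CC[SiH](CC)CC (Et3Si is present only in 6; its H stays in 7)
Why: In this Mukaiyama–Isayama peroxidation Co–H transfers H to the =CH2 of the electron-rich 1,1-disubstituted alkene much faster than to the trisubstituted enoate or the alkyne, the tertiary C5 radical is trapped by O2 from both faces (C5 racemic), and acidic methanolysis frees the hydroperoxide without starting the base-dependent ring closure.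

**Step 4**
Reactants: 7 methyl (2E)-5-hydroperoxy-3,5-dimethyltridec-2-en-12-ynoate (racemic)
Product: 8 methyl 2-[(3R,5S)-3,5-dimethyl-5-(oct-7-yn-1-yl)-1,2-dioxolan-3-yl]acetate
Conditions: chiral bifunctional iminophosphorane–urea catalyst (BIMP, tert-leucine-derived, P(4-MeOC6H4)3-based, 10 mol %), toluene (0.05 M), −20 °C; AcOH quench at full conversion; SiO2/normal-phase HPLC separation of the diastereomers; ee checked on a chiral phase
Reagents that add atoms: none
Why: Proposed new method: the hydroperoxide, far more acidic than any C–H of 7, protonates the iminophosphorane, the chiral cation/urea holds ROO− and H-bonds the ester carbonyl, and the α-effect peroxide anion closes 5-exo-trig on the Re face of C3 of the E-enoate, with the enolate protonated at once by the catalyst's conjugate acid so that retro-Michael and epoxide formation do not compete; because Me and CH2R at C5 are nearly isosteric the substrate has no bias of its own, so the catalyst sets C3 = R in both enantiomers (stereodivergent reaction on a racemic mixture), turning (5S)-7 into 8 (ring methyls trans) and (5R)-7 into the (3R,5R) diastereomer (ring methyls cis), which is removed by chromatography, so C3 is set by the catalyst and C5 by this separation (maximum yield 50 %); the closest known reaction types are the amine-promoted racemic peroxy-Michael cyclisation of hydroperoxy enoates to 1,2-dioxolanes and 1,2-dioxanes and the BIMP-catalysed enantioselective intramolecular oxa-Michael addition of alcohols to unactivated α,β-unsaturated esters.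

**Step 5**
Reactants: 9 (3Z)-hex-3-en-1-ol
Product: 10 (3Z)-hex-3-enal
Conditions: Dess–Martin periodinane (1.1 equiv), CH2Cl2, 0 °C, 1 h; cold pentane filtration, used at once
Reagents that add atoms: none
Why: Dess–Martin oxidation is fast, needs no base and does not over-oxidise, so the labile β,γ-unsaturated aldehyde is obtained without migration to the 2E-enal and with the Z-alkene intact.

**Step 6**
Reactants: 10 (3Z)-hex-3-enal
Product: 11 (1E,4Z)-1-iodohepta-1,4-diene
Conditions: CrCl2 (6 equiv), CHI3 (2 equiv), dioxane–THF 6:1, 0 to 22 °C, dark; AgNO3–SiO2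
Reagents that add atoms: iodoform, IC(I)I
Why: In this Takai olefination the gem-dichromium reagent adds to the aldehyde under neutral conditions and anti-elimination gives the E-vinyl iodide (about 8–10:1 in dioxane-rich solvent, minor 1Z isomer removed) without touching the skipped Z-alkene.

**Step 7**
Reactants: 8 methyl 2-[(3R,5S)-3,5-dimethyl-5-(oct-7-yn-1-yl)-1,2-dioxolan-3-yl]acetate; 11 (1E,4Z)-1-iodohepta-1,4-diene
Product: 13 methyl 2-[(3R,5S)-3,5-dimethyl-5-[(7E,9E,12Z)-pentadeca-7,9,12-trien-1-yl]-1,2-dioxolan-3-yl]acetate (target CNP0297319.1), via alkenylzirconocene 12 (not isolated)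
Conditions: Cp2Zr(H)Cl (1.1 equiv), THF, 0 to 22 °C, 20 min, dark; then 11 (1.2 equiv), Pd2(dba)3 (2.5 mol %), P(2-furyl)3 (10 mol %), 22 °C
Reagents that add atoms: zirconocene chloride hydride, [H][Zr](Cl)(C1C=CC=C1)C1C=CC=C1 (Zr is present only in 12; only its H stays in 13)
Why: Syn hydrozirconation of the terminal alkyne (faster than attack on the methyl ester or on the hindered di-tert-alkyl peroxide) gives the E-alkenylzirconocene, and the Negishi Pd-catalysed alkenyl–alkenyl coupling proceeds with retention in both partners to give the 7E,9E-diene; the conditions are base-free, so the two quaternary peroxy carbons cannot scramble by retro-Michael.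

**Compound list**
1 | methyl 3-methylbut-2-enoate | CC(C)=CC(=O)OC | starting material
2 | methyl (2E)-4-bromo-3-methylbut-2-enoate | COC(=O)/C=C(\C)CBr | intermediate
3 | deca-1,9-diyne | C#CCCCCCCC#C | starting material
4 | (deca-1-en-9-yn-2-yl)bis(2-methylpropyl)aluminium (not isolated) | C=C(CCCCCCC#C)[Al](CC(C)C)CC(C)C | intermediate
5 | methyl (2E)-3-methyl-5-methylidenetridec-2-en-12-ynoate | COC(=O)/C=C(\C)CC(=C)CCCCCCC#C | intermediate
6 | methyl (2E)-3,5-dimethyl-5-(triethylsilylperoxy)tridec-2-en-12-ynoate, racemic (not isolated) | COC(=O)/C=C(\C)CC(C)(CCCCCCC#C)OO[Si](CC)(CC)CC | intermediate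
7 | methyl (2E)-5-hydroperoxy-3,5-dimethyltridec-2-en-12-ynoate, racemic at C5 | COC(=O)/C=C(\C)CC(C)(CCCCCCC#C)OO | intermediate
8 | methyl 2-[(3R,5S)-3,5-dimethyl-5-(oct-7-yn-1-yl)-1,2-dioxolan-3-yl]acetate | C#CCCCCCC[C@@]1(C)C[C@](C)(CC(=O)OC)OO1 | intermediate
9 | (3Z)-hex-3-en-1-ol | CC/C=C\CCO | starting material
10 | (3Z)-hex-3-enal | CC/C=C\CC=O | intermediate
11 | (1E,4Z)-1-iodohepta-1,4-diene | CC/C=C\C/C=C/I | intermediate
12 | chlorobis(cyclopentadienyl)[(1E)-8-[(3S,5R)-5-(2-methoxy-2-oxoethyl)-3,5-dimethyl-1,2-dioxolan-3-yl]oct-1-en-1-yl]zirconium (not isolated; same ring configuration as 8) | Cl[Zr](C1C=CC=C1)(C1C=CC=C1)/C=C/CCCCCC[C@@]2(C)C[C@](C)(CC(=O)OC)OO2 | intermediate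
13 | methyl 2-[(3R,5S)-3,5-dimethyl-5-[(7E,9E,12Z)-pentadeca-7,9,12-trien-1-yl]-1,2-dioxolan-3-yl]acetate | CC/C=C\C/C=C/C=C/CCCCCC[C@@]1(C)C[C@](C)(CC(=O)OC)OO1 | target

**Total step count:** 7. **Longest linear sequence:** 5 (steps 1, 2, 3, 4, 7).

**Steps most likely to fail**

Step 4 carries the most risk, because catalyst control at a tetrasubstituted peroxy carbon is untested.
- The fallback sets out from 7 and comes back at 8.
- Racemic 7 is cyclised with an achiral promoter (Et2NH, CF3CH2OH, 22 °C).
- Chromatography gives racemic methyl 2-[(3R*,5S*)-3,5-dimethyl-5-(oct-7-yn-1-yl)-1,2-dioxolan-3-yl]acetate F1 and removes racemic methyl 2-[(3R*,5R*)-3,5-dimethyl-5-(oct-7-yn-1-yl)-1,2-dioxolan-3-yl]acetate F2.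
- The racemate is then resolved by preparative SFC on an amylose carbamate chiral phase, and the (3R,5S) enantiomer is 8.
- Absolute control thus moves from catalysis to a physical resolution of a small, UV-silent but well-behaved ester.

Step 2 is next. Its risks are some β-alane, Al/alkyne C–H exchange, attack at C2, and E/Z leakage through the π-allyl.
- The fallback sets out from 3 and comes back at 5, and it makes step 1 unnecessary.
- Zr-catalysed methylalumination of excess 3 (Me3Al, 10 mol % Cp2ZrCl2, CH2Cl2) gives (E)-dimethyl(2-methyldeca-1-en-9-yn-1-yl)aluminium F3.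
- Protonolysis of this alane gives 2-methyldec-1-en-9-yne F4.
- An EtAlCl2-promoted ene reaction of F4 with methyl but-2-ynoate adds C and H syn across the alkynoate, hence the E-enoate.
- The ene step gives 5 together with its double-bond isomer methyl (2E)-3,5-dimethyltrideca-2,5-dien-12-ynoate F5.
- Both alkenes give the same C5 radical under the conditions of step 3, so the mixture is carried on to 7.

Step 7 is third, because Zr–H meets both a peroxide and a methyl ester.
- The fallback sets out from 5 and from 10 and comes back at 13. The hydrometalation is done before any peroxide exists.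
- Treating 5 with Cp2Zr(H)Cl gives the alkenylzirconocene of the dienyne ester F6.
- Iodine converts it to methyl (2E,12E)-13-iodo-3-methyl-5-methylidenetrideca-2,12-dienoate F7.
- The conditions of step 3 give methyl (2E,12E)-13-iodo-3,5-dimethyl-5-(triethylsilylperoxy)trideca-2,12-dienoate F8 and then methyl (2E,12E)-5-hydroperoxy-13-iodo-3,5-dimethyltrideca-2,12-dienoate F9.
- The conditions of step 4 give methyl 2-[(3R,5S)-5-[(7E)-8-iodooct-7-en-1-yl]-3,5-dimethyl-1,2-dioxolan-3-yl]acetate F10.
- In parallel, aldehyde 10 is converted by the boron variant of the Takai olefination (Cl2CHBpin, CrCl2, LiI) to 2-[(1E,4Z)-hepta-1,4-dien-1-yl]-4,4,5,5-tetramethyl-1,3,2-dioxaborolane F11.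
- A Suzuki–Miyaura coupling of F10 and F11 (Pd(dppf)Cl2, aq. K3PO4, THF, 22 °C) gives 13.

**Further compounds**
F1 | step 4 | racemic methyl 2-[(3R*,5S*)-3,5-dimethyl-5-(oct-7-yn-1-yl)-1,2-dioxolan-3-yl]acetate | C#CCCCCCC[C@@]1(C)C[C@](C)(CC(=O)OC)OO1.C#CCCCCCC[C@]1(C)C[C@@](C)(CC(=O)OC)OO1
F2 | step 4 | racemic methyl 2-[(3R*,5R*)-3,5-dimethyl-5-(oct-7-yn-1-yl)-1,2-dioxolan-3-yl]acetate | C#CCCCCCC[C@]1(C)C[C@](C)(CC(=O)OC)OO1.C#CCCCCCC[C@@]1(C)C[C@@](C)(CC(=O)OC)OO1
F3 | step 2 | (E)-dimethyl(2-methyldeca-1-en-9-yn-1-yl)aluminium | C[Al](C)/C=C(\C)CCCCCCC#C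
F4 | step 2 | 2-methyldec-1-en-9-yne | C=C(C)CCCCCCC#C
F5 | step 2 | methyl (2E)-3,5-dimethyltrideca-2,5-dien-12-ynoate (5E/5Z mixture) | COC(=O)/C=C(\C)CC(C)=CCCCCCC#C
F6 | step 7 | alkenylzirconocene of the dienyne ester: chlorobis(cyclopentadienyl)[(1E,11E)-13-methoxy-11-methyl-9-methylidene-13-oxotrideca-1,11-dien-1-yl]zirconium | COC(=O)/C=C(\C)CC(=C)CCCCCC/C=C/[Zr](Cl)(C1C=CC=C1)C1C=CC=C1
F7 | step 7 | methyl (2E,12E)-13-iodo-3-methyl-5-methylidenetrideca-2,12-dienoate | COC(=O)/C=C(\C)CC(=C)CCCCCC/C=C/I
F8 | step 7 | methyl (2E,12E)-13-iodo-3,5-dimethyl-5-(triethylsilylperoxy)trideca-2,12-dienoate (racemic) | COC(=O)/C=C(\C)CC(C)(CCCCCC/C=C/I)OO[Si](CC)(CC)CC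
F9 | step 7 | methyl (2E,12E)-5-hydroperoxy-13-iodo-3,5-dimethyltrideca-2,12-dienoate (racemic) | COC(=O)/C=C(\C)CC(C)(CCCCCC/C=C/I)OO
F10 | step 7 | methyl 2-[(3R,5S)-5-[(7E)-8-iodooct-7-en-1-yl]-3,5-dimethyl-1,2-dioxolan-3-yl]acetate | I/C=C/CCCCCC[C@@]1(C)C[C@](C)(CC(=O)OC)OO1
F11 | step 7 | 2-[(1E,4Z)-hepta-1,4-dien-1-yl]-4,4,5,5-tetramethyl-1,3,2-dioxaborolane | CC/C=C\C/C=C/B1OC(C)(C)C(C)(C)O1
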